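The start rate of these flasks cannot be read: Monday's first two readings of target, 3.6% after 1.00 h and 3.5% after 3.00 h, each carry a scatter of 1 percentage point, so no slope comes from that pair. What can be reckoned is the slowing.

| flask | substrate | free catalyst | impurity | temperature | remark | time |
|---|---|---|---|---|---|---|
| Monday's | 0.020 M | 0.75 mol% | 39 µM | −45 °C | run made earlier |  |
| Wednesday's | 0.020 M | 3 mol% | 39 µM | −20 °C | run made earlier |  |
| Thursday's | 0.030 M | 1.5 mol% | 39 µM | −45 °C | run made earlier |  |
| south | 0.020 M | 1.5 mol% | 39 µM | 0 °C |  | 2.0 h |
| south-east | 0.020 M | 1.5 mol% | 39 µM | −20 °C |  | 2.0 h |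
| south-west | 0.020 M | 1.5 mol% | 39 µM | −40 °C |  | 2.0 h |

- Monday's (time / h: target / %, side product / %): 1.00: 3.6, 0; 3.00: 3.5, 0; 5.00: 4.8, 1.6; 8.00: 5.9, 0.4; 12.0: 8.7, 0.7; 15.0: 10.8, 0.8; 20.0: 12.6, 1.4
- Wednesday's (time / h: target / %, side product / %): 0.667: 27.6, 2.2; 1.33: 40.3, 2.6; 2.50: 49.6, 8.4; 4.00: 55.8, 14.3; 5.00: 58.8, 15.1
- Thursday's (time / h: target / %, side product / %): 4.00: 8.0, 2.1; 8.00: 10.1, 1.9; 12.0: 15.9, 1.5; 15.0: 14.6, 1.7; 20.0: 20.0, 2.5

(readings scatter by 1 percentage point)

- the flask with the highest share of target in all that became target or side product ("all alike" if they lie within 1.5 percentage points) (south / south-east / south-west / all alike)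
- share of target in all that became target or side product, south
- share of target in all that became target or side product, south-east
- share of target in all that became target or side product, south-west

- in percentages every species weighs as the substrate in it: one side product counts as two
- steps under discussion: free catalyst + impurity -> spent catalyst; substrate + free catalyst -> catalyst intermediate; catalyst intermediate <-> free catalyst + target; substrate + target -> side product

1. The reckoning here assumes that the impurity takes its share of the free catalyst first; its charge is smaller than the catalyst's, so catalyst remains afterwards. In all 3 new flasks this leaves an active catalyst, c_act, of 261 µM, a factor 87.0% on the rate.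

2. Take the step between catalyst intermediate and target as settled. Free catalyst then falls as c_act divided by c_target, which is product inhibition. The rate falls with each gain of target, so c_target squared should grow as G · c_act · c_substrate · time.

3. The last readings give G as 0.143 h⁻¹ on Monday and 0.146 h⁻¹ on Thursday. Two different charges agree within their scatter.

4. Side product grows with c_substrate · c_target, so its rate climbs as the target's rate falls. Accumulated, c_act drops out: side product over target rises linearly, by b per hour at 0.020 M substrate, the side clock. It holds while substrate stands.

5. Wednesday's reading gives 0.0641 h⁻¹ at −20 °C. Monday's gives 0.005556 h⁻¹ at −45 °C, a weak reading given the scatter of 1 point. Together they give 47.0 kJ mol⁻¹.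

6. Over 2.0 h the ratio is 0.657 in south, 0.128 in south-east and 0.0189 in south-west. The own reckoning of the share is therefore 60.4%, 88.6% and 98.1%, highest in south-west.

The forecast, resting on “strong product inhibition”, gave 71%, 85% and 97.5%, with south-west first.

The flasks give 66.2%, 84.7% and 98.2%, with south-west highest.

    free catalyst + impurity → spent catalyst (k = 25000 M⁻¹ s⁻¹, Ea = 31.0 kJ mol⁻¹)
    substrate + free catalyst → catalyst intermediate (k = 400 M⁻¹ min⁻¹, Ea = 49.0 kJ mol⁻¹)
    catalyst intermediate ⇌ free catalyst + target (K = 0.00240 M, k = 200 min⁻¹, Ea = 53.0 kJ mol⁻¹, ΔH = 26.0 kJ mol⁻¹)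
    substrate + target → side product (k = 0.640 M⁻¹ min⁻¹, Ea = 60.0 kJ mol⁻¹)
    (constants at 0 °C)

South's simulated ratio of 0.511 equals 1.56 h on its side clock. The neighbour of south charged with 6 mol% has c_act of 1160 µM and reaches 82.8% target. Scaling the clock by c_act and target squared gives 0.604 h, a ratio of 0.198 and a share of 83.5%. That neighbour gives 87.2%.

All runs stem from a simulated flask with constants of no real substance, noise included.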